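Ring C is numbered C1 (quaternary: CH3 and Ca of the Ca=Cb link to coumarin A), C2, C3, C4 (CH3), C5 and C6 (coumarin B). Its methyl groups stand para on C1 and C4, so ring C is a masked, symmetric 1,4-dimethylcyclohexa-1,3-diene. This achiral diene and acrolein are the precursors. One iminium-catalysed Diels–Alder reaction bonds Ca to C1 and Cb to C4, closes a bicyclo[2.2.2]octene and fixes quaternary C1 absolutely, with no regiochemical issue. The C4–Cb bond is temporary. After deformylation, oxygen insertion replaces it by C4–O on the Ca face, and a suprafacial Claisen shift hands that face on to C6. A double aldol–lactonisation then builds both coumarins.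

Key step: step 3

Remark on the chemistry: Ca is the CH2 terminus and Cb the α-carbon of acrolein. In the numbering above the target is C1 (R), C6 (R), with Ca and coumarin B on the same ring face. 2,4-Dihydroxy-3-methoxybenzaldehyde is taken as purchasable.

Step 1
Reactants: 1 p-xylene
Product: 2 1,4-dimethylcyclohexa-1,4-diene
Conditions: Li, NH3(l), EtOH, Et2O, −78 to −33 °C
Reagents that add atoms: none
Why: Birch reduction of a 1,4-dialkylbenzene protonates two unsubstituted para positions, so both methyl groups stay on the two isolated double bonds and no stereocentre arises.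

Step 2
Reactants: 2 1,4-dimethylcyclohexa-1,4-diene
Product: 3 1,4-dimethylcyclohexa-1,3-diene
Conditions: KOtBu (0.2 equiv), DMSO, rt, N2; distillation
Reagents that add atoms: none
Why: Base-mediated prototropic isomerisation through the pentadienyl anion equilibrates the skipped and conjugated dienes and favours the conjugated isomer that keeps both methyl groups on trisubstituted double bonds; residual 1 and 2 are inert in step 3.

Step 3
Reactants: 3 1,4-dimethylcyclohexa-1,3-diene, 4 acrolein
Product: 7 endo-(1R,2R,4R)-1,4-dimethylbicyclo[2.2.2]oct-5-ene-2-carbaldehyde, via acrolein iminium chloride 5 (not isolated), via cycloadduct iminium chloride 6 (not isolated)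
Conditions: (5S)-5-benzyl-2,2,3-trimethylimidazolidin-4-one·HCl (20 mol %), MeCN–H2O 95:5, 0 °C to rt; SiO2 chromatography to remove the exo isomer
Reagents that add atoms: water, O
Why: Acrolein condenses with the secondary amine salt to the (E)-iminium ion 5, whose lowered LUMO undergoes a concerted but asynchronous [4+2] cycloaddition with the electron-rich diene 3, and the water in the medium hydrolyses 6 and returns the catalyst. The closest known reaction type is the imidazolidinone-catalysed enantioselective Diels–Alder reaction of cyclohexa-1,3-diene with acrolein, applied here to its 1,4-dimethyl homologue. The single new ring (C1–Ca–Cb–C4–C5=C6) is closed by intermolecular suprafacial/suprafacial cycloaddition that forms C1–Ca and C4–Cb in one event and so bridges ring C into a bicyclo[2.2.2]octene. Cb becomes R because the benzyl group of the (5S)-catalyst covers one face of the iminium alkene and the diene adds to the open face, while C1 and C4 (both R as bridgeheads) follow from the endo orientation, in which the iminium carbon lies under C5–C6 and away from the C2–C3 ethano bridge. Regioselectivity is not needed because the two diene termini are equivalent, but facial and endo selectivity are both needed, since an exo adduct formed on the same iminium face carries mirror-image bridgeheads; the endo aldehyde is therefore purified before Cb is erased in step 4.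

Step 4
Reactants: 7 endo-(1R,2R,4R)-1,4-dimethylbicyclo[2.2.2]oct-5-ene-2-carbaldehyde
Product: 8 (1R,4R)-1,4-dimethylbicyclo[2.2.2]oct-5-en-2-one
Conditions: O2 (1 atm), Cu(OAc)2 (10 mol %), 2,2′-bipyridine (10 mol %), DABCO, DMF, 40 °C
Reagents that add atoms: dioxygen, O=O
Why: Copper-catalysed aerobic oxidative deformylation of an α-branched aldehyde oxygenates the enolised Cb and expels the formyl carbon as formic acid; the C5=C6 bond has no allylic hydrogen and is left alone, and C1 and C4 are untouched while Cb stops being stereogenic.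

Step 5
Reactants: 8 (1R,4R)-1,4-dimethylbicyclo[2.2.2]oct-5-en-2-one
Product: 9 (1R,5R)-1,5-dimethyl-2-oxabicyclo[3.2.2]non-6-en-3-one
Conditions: mCPBA (1.2 equiv), CH2Cl2–aq. phosphate buffer (pH 7.5), 0 °C to rt; used after filtration through Et3N-deactivated SiO2
Reagents that add atoms: mCPBA (3-chloroperoxybenzoic acid), OOC(=O)c1cccc(Cl)c1
Why: In this Baeyer–Villiger oxidation the tertiary, allylic bridgehead C4 migrates in preference to CaH2 and with retention, so the new C4–O bond lies on the ring face that carries Ca; buffering keeps the tertiary allylic lactone from ionising, and the hindered, inductively deactivated C5=C6 bond is the slower site for the peracid.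

Step 6
Reactants: 9 (1R,5R)-1,5-dimethyl-2-oxabicyclo[3.2.2]non-6-en-3-one
Product: 10 (1R,5R)-1,5-dimethyl-2-oxabicyclo[3.2.2]non-6-en-3-ol (anomer mixture)
Conditions: iBu2AlH (1.1 equiv), CH2Cl2, −78 °C; aq. potassium sodium tartrate
Reagents that add atoms: none
Why: Partial lactone reduction with diisobutylaluminium hydride at low temperature stops at the hemiacetal oxidation level and brings Cb to the aldehyde level in one operation; C1 and C4 are not touched and the anomeric centre is irrelevant.

Step 7
Reactants: 10 (1R,5R)-1,5-dimethyl-2-oxabicyclo[3.2.2]non-6-en-3-ol, 11 malonic acid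
Product: 14 (E)-4-[(1R,4R)-4-hydroxy-1,4-dimethylcyclohex-2-en-1-yl]but-3-enoic acid, via open hydroxy aldehyde 12 (not isolated), via alkylidenemalonic acid 13 (not isolated)
Conditions: malonic acid (1.5 equiv), piperidinium acetate (5 mol %), DMSO, 90–100 °C
Reagents that add atoms: none
Why: In this deconjugative Knoevenagel–Doebner condensation the ring-opened form 12 condenses with malonic acid and 13 decarboxylates with shift of the double bond to Ca=Cb, giving the alk-3-enoic acid whose E geometry is enforced by the bulky quaternary C1; the weakly acidic, strongly solvating medium should spare the tertiary allylic alcohol.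

Step 8
Reactants: 14 (E)-4-[(1R,4R)-4-hydroxy-1,4-dimethylcyclohex-2-en-1-yl]but-3-enoic acid, 15 trimethyl orthoacetate
Product: 18 methyl (E)-4-[(1R,2R)-2-(2-methoxy-2-oxoethyl)-1,4-dimethylcyclohex-3-en-1-yl]but-3-enoate, via hydroxy methyl ester 16 (not isolated), via mixed ketene acetal 17 (not isolated)
Conditions: MeC(OMe)3 (excess), 100 °C; then EtCO2H (10 mol %), o-xylene, 140 °C, MeOH distilled off
Reagents that add atoms: none
Why: The orthoester first methylates the carboxylic acid, and the Johnson–Claisen rearrangement of 17 then carries the acetate unit from O–C4 to C6 across one ring face (suprafacial [3,3] shift with the C4–O bond pseudo-axial), which sets C6 cis to Ca and moves the alkene to C4=C5 with fixed regiochemistry.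

Step 9
Reactants: 19 2,4-dihydroxy-3-methoxybenzaldehyde
Product: 21 3-methoxy-2,4-bis(methoxymethoxy)benzaldehyde, via disodium bis-phenoxide 20 (not isolated)
Conditions: NaH (2.4 equiv), MOMCl (2.4 equiv), DMF, 0 °C to rt
Reagents that add atoms: chloromethyl methyl ether (MOMCl), COCCl
Why: Williamson-type O-alkylation of both phenoxides; full deprotonation with NaH is used because the 2-OH is hydrogen-bonded to the formyl group.

Step 10
Reactants: 18 methyl (E)-4-[(1R,2R)-2-(2-methoxy-2-oxoethyl)-1,4-dimethylcyclohex-3-en-1-yl]but-3-enoate, 21 3-methoxy-2,4-bis(methoxymethoxy)benzaldehyde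
Product: 23 bis-aldol adduct (each ester α-carbon now bears a hydroxy[3-methoxy-2,4-bis(methoxymethoxy)phenyl]methyl group; epimer mixture at the four new centres), via dilithium bis-enolate 22 (not isolated)
Conditions: iPr2NLi (2.3 equiv), THF, −78 °C; 21 (2.5 equiv), −78 °C; AcOH quench at −78 °C
Reagents that add atoms: none
Why: This is a twofold directed aldol addition in which the A-chain dienolate reacts at its α-carbon because its γ-carbon Ca is neopentylic, and condensation between the two chains is excluded by the E alkene; the four new stereocentres need no control since step 11 erases them, and C1, C6 and the Ca=Cb geometry are not involved.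

Step 11
Reactants: 23 bis-aldol adduct
Product: 26 target CNP0264408.1, via tetraphenol bis-aldol 24 (not isolated), via bis(4-hydroxychroman-2-one) 25 (not isolated)
Conditions: HCl (ca. 1 M), MeOH–THF, 55 °C
Reagents that add atoms: none
Why: Acidic methanolysis removes the four MOM acetals, each freed 2-OH lactonises onto the neighbouring ester and the electron-rich benzylic alcohols dehydrate (acid-catalysed lactonisation and E1 dehydration); the push–pull aryl acrylate units can equilibrate their geometry under acid, so the two coumarin lactones are the thermodynamic sink, and such conditions are known to spare trisubstituted alkenes.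

Compound list
1 | p-xylene | Cc1ccc(C)cc1 | starting material
2 | 1,4-dimethylcyclohexa-1,4-diene | CC1=CCC(C)=CC1 | intermediate
3 | 1,4-dimethylcyclohexa-1,3-diene | CC1=CC=C(C)CC1 | intermediate
4 | acrolein | C=CC=O | starting material
5 | (E)-iminium chloride from acrolein and (5S)-5-benzyl-2,2,3-trimethylimidazolidin-4-one | C=C/C=[N+]1/C(C)(C)N(C)C(=O)[C@@H]1Cc2ccccc2.[Cl-] | intermediate
6 | iminium chloride of the endo cycloadduct | C[C@]12CC[C@](C)(C=C1)[C@H](/C=[N+]3/C(C)(C)N(C)C(=O)[C@@H]3Cc4ccccc4)C2.[Cl-] | intermediate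
7 | endo-(1R,2R,4R)-1,4-dimethylbicyclo[2.2.2]oct-5-ene-2-carbaldehyde | C[C@]12CC[C@](C)(C=C1)[C@H](C=O)C2 | intermediate
8 | (1R,4R)-1,4-dimethylbicyclo[2.2.2]oct-5-en-2-one | C[C@]12CC[C@](C)(C=C1)C(=O)C2 | intermediate
9 | (1R,5R)-1,5-dimethyl-2-oxabicyclo[3.2.2]non-6-en-3-one | C[C@]12CC[C@](C)(C=C1)OC(=O)C2 | intermediate
10 | (1R,5R)-1,5-dimethyl-2-oxabicyclo[3.2.2]non-6-en-3-ol, anomer mixture | C[C@]12CC[C@](C)(C=C1)OC(O)C2 | intermediate
11 | malonic acid | OC(=O)CC(=O)O | starting material
12 | 2-[(1R,4R)-4-hydroxy-1,4-dimethylcyclohex-2-en-1-yl]acetaldehyde | O=CC[C@@]1(C)CC[C@@](C)(O)C=C1 | intermediate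
13 | 2-{2-[(1R,4R)-4-hydroxy-1,4-dimethylcyclohex-2-en-1-yl]ethylidene}malonic acid | OC(=O)C(=CC[C@@]1(C)CC[C@@](C)(O)C=C1)C(=O)O | intermediate
14 | (E)-4-[(1R,4R)-4-hydroxy-1,4-dimethylcyclohex-2-en-1-yl]but-3-enoic acid | OC(=O)C/C=C/[C@@]1(C)CC[C@@](C)(O)C=C1 | intermediate
15 | trimethyl orthoacetate | CC(OC)(OC)OC | starting material
16 | methyl (E)-4-[(1R,4R)-4-hydroxy-1,4-dimethylcyclohex-2-en-1-yl]but-3-enoate | COC(=O)C/C=C/[C@@]1(C)CC[C@@](C)(O)C=C1 | intermediate
17 | methyl (E)-4-{(1R,4R)-4-[(1-methoxyethenyl)oxy]-1,4-dimethylcyclohex-2-en-1-yl}but-3-enoate | COC(=O)C/C=C/[C@@]1(C)CC[C@@](C)(OC(=C)OC)C=C1 | intermediate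
18 | methyl (E)-4-[(1R,2R)-2-(2-methoxy-2-oxoethyl)-1,4-dimethylcyclohex-3-en-1-yl]but-3-enoate | COC(=O)C/C=C/[C@@]1(C)CCC(C)=C[C@H]1CC(=O)OC | intermediate
19 | 2,4-dihydroxy-3-methoxybenzaldehyde | O=Cc1ccc(O)c(OC)c1O | starting material
20 | disodium 4-formyl-2-methoxybenzene-1,3-diolate | [Na+].[Na+].O=Cc1ccc([O-])c(OC)c1[O-] | intermediate
21 | 3-methoxy-2,4-bis(methoxymethoxy)benzaldehyde | O=Cc1ccc(OCOC)c(OC)c1OCOC | intermediate
22 | dilithium bis-enolate of 18 (ester enolate on the C6 chain, dienolate on the C1 chain; ring C as in 18) | [Li+].[Li+].COC([O-])=C/C=C/[C@@]1(C)CCC(C)=C[C@H]1C=C([O-])OC | intermediate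
23 | bis-aldol adduct of 18 with two molecules of 21 (ring C spatially as in 18, E alkene, carbinol and α centres mixed) | COC(=O)C(C(O)c1ccc(OCOC)c(OC)c1OCOC)/C=C/[C@@]2(C)CCC(C)=C[C@H]2C(C(=O)OC)C(O)c3ccc(OCOC)c(OC)c3OCOC | intermediate
24 | tetraphenol obtained from 23 by loss of the four MOM groups | COC(=O)C(C(O)c1ccc(O)c(OC)c1O)/C=C/[C@@]2(C)CCC(C)=C[C@H]2C(C(=O)OC)C(O)c3ccc(O)c(OC)c3O | intermediate
25 | bis(4,7-dihydroxy-8-methoxychroman-2-one) carrying ring C at C3 of one unit and the Ca=Cb link at C3 of the other | COc1c(O)ccc2C(O)C(/C=C/[C@@]3(C)CCC(C)=C[C@H]3C4C(O)c5ccc(O)c(OC)c5OC4=O)C(=O)Oc12 | intermediate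
26 | CNP0264408.1, 7-hydroxy-3-{(1R,6R)-6-[(E)-2-(7-hydroxy-8-methoxy-2-oxo-2H-chromen-3-yl)ethenyl]-3,6-dimethylcyclohex-2-en-1-yl}-8-methoxy-2H-chromen-2-one | COc1c(O)ccc2cc(/C=C/[C@@]3(C)CCC(C)=C[C@H]3c3cc4ccc(O)c(OC)c4oc3=O)c(=O)oc12 | target

Total step count: 11. Longest linear sequence: 10 (steps 1–8, 10 and 11; step 9 is a side branch).

Steps most likely to fail

Step 3. The diene is substituted at both reacting termini and may add too slowly to the iminium ion. Acrolein oligomerisation and acid-promoted diene isomerisation could then take over, or the endo and facial preferences could erode. The fallback replaces amine catalysis by an auxiliary-controlled, Lewis-acid-promoted Diels–Alder reaction. It sets out from diene 3. Cycloaddition with commercial (S)-3-acryloyl-4-benzyloxazolidin-2-one under Et2AlCl (CH2Cl2, −78 °C) should give the endo bicyclic imide F1. The chelated s-cis acryloyl unit is attacked anti to the benzyl group, which corresponds to the same R configuration at Cb, and minor diastereomers can be removed by crystallisation or chromatography. LiBH4 (Et2O, 1 equiv H2O, 0 °C) releases the auxiliary and gives the primary alcohol F2. Oxidation with DMP (CH2Cl2, rt) returns to the route at aldehyde 7.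

Step 5. Peracid addition to the hindered carbonyl may be slow enough for epoxidation of C5=C6 to compete. Traces of acid may also trigger allylic migration of the lactone oxygen from C4 to C6, which would disable step 8. The fallback accepts that migration and replaces the sigmatropic transfer by a double-inversion allylic alkylation, so it also bypasses steps 6–8. It sets out from ketone 8.
- (Me3SiO)2 with catalytic Me3SiOTf (CH2Cl2, −40 °C, then warming) is an oxidant system that leaves isolated alkenes alone. It should deliver the cis-fused γ-lactone F3, with oxygen on C6 on the Ca face.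
- NaCH(CO2Me)2 and Pd(PPh3)4 (THF, 65 °C, Tsuji–Trost reaction) follow. Zerovalent palladium ionises the lactone anti, and the soft nucleophile attacks anti at the less substituted terminus C6. The result is net retention, giving the malonate acid F4.
- BH3·SMe2 (THF, 0 °C) reduces only the acid to the alcohol F5, and DMP gives the aldehyde F6.
- Malonic acid with piperidinium acetate in DMSO gives the butenoic acid F7.
- Krapcho demethoxycarbonylation (LiCl, H2O, DMSO, 150 °C) gives the acid ester F8.
- TMSCHN2 (MeOH–toluene) rejoins the route at diester 18.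

Step 8. Ionisation and dehydration of the tertiary allylic alcohol in the hot, acidic orthoester medium may outrun ketene acetal formation. The fallback uses ionic, palladium-mediated carbon transfer at lower temperature instead of the [3,3] shift. It sets out from acid 14. TMSCHN2 gives hydroxy ester 16, isolated this time, and Ac2O, Et3N and DMAP (CH2Cl2, rt to 40 °C) give the tertiary allylic acetate F9. NaCH(CO2Me)2 with Pd(PPh3)4 (THF, 65 °C) should give the triester F10 by anti ionisation and anti attack at C6, again with net retention on the Ca face. Krapcho demethoxycarbonylation (LiCl, H2O, DMSO, 150 °C) comes back to the route at diester 18.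

Further compounds
F1 | step 3 | (S)-4-benzyl-3-[(1R,2R,4R)-1,4-dimethylbicyclo[2.2.2]oct-5-ene-2-carbonyl]oxazolidin-2-one | C[C@]12CC[C@](C)(C=C1)[C@H](C(=O)N3[C@@H](Cc4ccccc4)COC3=O)C2
F2 | step 3 | [(1R,2R,4R)-1,4-dimethylbicyclo[2.2.2]oct-5-en-2-yl]methanol | C[C@]12CC[C@](C)(C=C1)[C@H](CO)C2
F3 | step 5 | (3aR,7aR)-3a,6-dimethyl-3a,4,5,7a-tetrahydro-1-benzofuran-2(3H)-one | C[C@]12CCC(C)=C[C@H]1OC(=O)C2
F4 | step 5 | 2-[(1R,2S)-2-(1,3-dimethoxy-1,3-dioxopropan-2-yl)-1,4-dimethylcyclohex-3-en-1-yl]acetic acid | OC(=O)C[C@@]1(C)CCC(C)=C[C@H]1C(C(=O)OC)C(=O)OC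
F5 | step 5 | dimethyl 2-[(1S,6R)-6-(2-hydroxyethyl)-3,6-dimethylcyclohex-2-en-1-yl]malonate | OCC[C@@]1(C)CCC(C)=C[C@H]1C(C(=O)OC)C(=O)OC
F6 | step 5 | dimethyl 2-[(1S,6R)-3,6-dimethyl-6-(2-oxoethyl)cyclohex-2-en-1-yl]malonate | O=CC[C@@]1(C)CCC(C)=C[C@H]1C(C(=O)OC)C(=O)OC
F7 | step 5 | (E)-4-[(1R,2S)-2-(1,3-dimethoxy-1,3-dioxopropan-2-yl)-1,4-dimethylcyclohex-3-en-1-yl]but-3-enoic acid | OC(=O)C/C=C/[C@@]1(C)CCC(C)=C[C@H]1C(C(=O)OC)C(=O)OC
F8 | step 5 | (E)-4-[(1R,2R)-2-(2-methoxy-2-oxoethyl)-1,4-dimethylcyclohex-3-en-1-yl]but-3-enoic acid | OC(=O)C/C=C/[C@@]1(C)CCC(C)=C[C@H]1CC(=O)OC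
F9 | step 8 | methyl (E)-4-[(1R,4R)-4-acetoxy-1,4-dimethylcyclohex-2-en-1-yl]but-3-enoate | COC(=O)C/C=C/[C@@]1(C)CC[C@@](C)(OC(C)=O)C=C1
F10 | step 8 | dimethyl 2-{(1S,6R)-6-[(E)-4-methoxy-4-oxobut-1-en-1-yl]-3,6-dimethylcyclohex-2-en-1-yl}malonate | COC(=O)C/C=C/[C@@]1(C)CCC(C)=C[C@H]1C(C(=O)OC)C(=O)OC
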